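**Retrosynthetic overview**
1. The C6–O ester bond is made with inversion: the carboxylate of hydroxy acid 15 displaces a 6α-sulfonate (16) that is generated in the same flask by ε-oxygenation of trienyl acetate 8.
2. The C3–OH bond is made last by enolate hydroxylation of ester 17; 8 comes from linear dienone 7 by thermodynamic enol acetylation, and 7 from octalone 6 by dehydrogenation.
3. Octalone 6 comes from Robinson annulation of (3S)-2,3-dimethylcyclohexanone 3 with methyl vinyl ketone; 3 comes from asymmetric conjugate methylation of 2-methylcyclohexenone.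
4. Acid 15 comes from cross-metathesis of (2S,3S)-3-methylpent-4-en-2-ol 13 with sorbic acid; 13 comes from Brown (Z)-crotylboration of acetaldehyde.
5. Ring order: ring A is the starting cyclohexenone; ring B is closed onto it by the Robinson annulation; no further ring is formed.

Assumption: the core is numbered as naphthalen-2(3H)-one (C2 ketone, C3 CH–OH, C4a quaternary C–CH3, C5 CH–CH3, C6 CH–O-acyl); β is the face of the C4a methyl. Read this way the target is (3R,4aR,5R,6S) with C4a-Me, C5-Me and C6-O all β and C3-OH α; the acyl chain is (2E,4E,6S,7S), syn.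

**Route**

Step 1
Reactants: 1 2-methylcyclohex-2-en-1-one
Product: 3 (3S)-2,3-dimethylcyclohexan-1-one, via aluminium enolate 2 (not isolated)
Conditions: Me3Al (1.4 equiv), CuTC (2 mol %), chiral phosphoramidite (4 mol %; antipode that gives 3S), Et2O, −30 °C; then 1 M HCl
Reagents that add atoms: trimethylaluminium, C[Al](C)C
Why: Copper-catalysed asymmetric conjugate addition to a 2-substituted cyclohexenone; the chiral Cu–phosphoramidite complex delivers methyl to one enone face and sets C3 (S), while C2 is left as an epimer mixture that is enolised away in step 2.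

Step 2
Reactants: 3 (3S)-2,3-dimethylcyclohexan-1-one; 4 methyl vinyl ketone
Product: 6 (4aR,5S)-4a,5-dimethyl-4,4a,5,6,7,8-hexahydronaphthalen-2(3H)-one, via Michael diketone 5 (not isolated)
Conditions: H2SO4 (cat.), toluene, 0 °C to reflux (Dean–Stark)
Reagents that add atoms: none
Why: Acid-catalysed Robinson annulation (Michael addition of the more substituted enol, aldol condensation, dehydration); the enone adds to C2 anti to the pseudoaxial C3 methyl (A1,2 strain), so the new quaternary centre carries its methyl cis to the C5 methyl (4aR).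

Step 3
Reactants: 6 (4aR,5S)-4a,5-dimethyl-4,4a,5,6,7,8-hexahydronaphthalen-2(3H)-one
Product: 7 (4aR,5S)-4a,5-dimethyl-4,4a,5,6-tetrahydronaphthalen-2(3H)-one
Conditions: chloranil (1.3 equiv), t-BuOH, reflux
Reagents that add atoms: none
Why: Quinone dehydrogenation through the extended dienol (hydride loss from C7, then proton loss) gives the linear 1(8a),7-dienone, the same γ,δ-dehydrogenation that turns steroidal 4-en-3-ones into 4,6-dien-3-ones; no stereocentre is touched.

Step 4
Reactants: 7 (4aR,5S)-4a,5-dimethyl-4,4a,5,6-tetrahydronaphthalen-2(3H)-one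
Product: 8 (4aR,5S)-4a,5-dimethyl-3,4,4a,5-tetrahydronaphthalen-2-yl acetate
Conditions: isopropenyl acetate (solvent), TsOH·H2O (5 mol %), reflux, acetone distilled off
Reagents that add atoms: isopropenyl acetate, CC(=C)OC(C)=O
Why: Acid-catalysed thermodynamic enol acetylation; reversible protonation funnels the dienone to the linearly conjugated trienyl acetate by loss of the ε-hydrogen at C6, as in the conversion of steroidal 4,6-dien-3-ones into 3,5,7-trienyl acetates, and no stereocentre is formed.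

Step 5
Reactants: 9 acetaldehyde; 10 cis-but-2-ene
Product: 13 (2S,3S)-3-methylpent-4-en-2-ol, via crotylborane 11 (not isolated), via borinate 12 (not isolated)
Conditions: t-BuOK, n-BuLi, THF, −78 to −45 °C; (+)-Ipc2BOMe, −78 °C; BF3·OEt2; 9, −78 °C; then NaOH, H2O2
Reagents that add atoms: none
Why: Brown asymmetric crotylboration; the (Z)-crotylborane reacts through a chair Zimmerman–Traxler transition state to give the syn adduct, and the (+)-Ipc2B groups (from (−)-α-pinene) select the Re face of acetaldehyde, setting 2S,3S.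

Step 6
Reactants: 13 (2S,3S)-3-methylpent-4-en-2-ol; 14 sorbic acid
Product: 15 (2E,4E,6S,7S)-7-hydroxy-6-methylocta-2,4-dienoic acid
Conditions: Hoveyda–Grubbs II (5 mol %), 14 (4 equiv), CH2Cl2, 40 °C
Reagents that add atoms: none
Why: Olefin cross-metathesis at the distal, less electron-poor C4=C5 bond of sorbic acid with loss of propene; the new conjugated double bond forms E under thermodynamic control and the two stereocentres are not involved.

Step 7
Reactants: 8 (4aR,5S)-4a,5-dimethyl-3,4,4a,5-tetrahydronaphthalen-2-yl acetate; 15 (2E,4E,6S,7S)-7-hydroxy-6-methylocta-2,4-dienoic acid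
Product: 17 (4aR,5R,6S)-6-[(2E,4E,6S,7S)-7-hydroxy-6-methylocta-2,4-dienoyloxy]-4a,5-dimethyl-4,4a,5,6-tetrahydronaphthalen-2(3H)-one, via 6α-nosylate 16 (not isolated)
Conditions: (4-O2NC6H4SO2O)2 (1.05 equiv), i-PrOH (1.5 equiv), EtOAc, −20 °C to rt; then 15 (1.3 equiv), Cs2CO3 (1.15 equiv), DMF, 0 °C to rt
Reagents that add atoms: none
Why: Proposed new method: the trienyl acetate attacks the peroxide O–O bond through its terminal ε-carbon C6 from the face anti to the axial C4a methyl, giving 6α-nosylate 16, a doubly vinylogous α-sulfonyloxy ketone that resists ionisation, and the caesium carboxylate then displaces nosylate by SN2 with inversion to form the 6β (6S) C–O ester bond, so the nucleophile ends on the hindered face that no direct oxidant would choose; the closest known reaction types are α-sulfonyloxylation of enol acetates and silyl enol ethers with arenesulfonyl peroxides followed by SN2 displacement of the α-sulfonyloxy ketone, and the vinylogous peracid oxidation of dienol esters.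

Step 8
Reactants: 17 (4aR,5R,6S)-6-[(2E,4E,6S,7S)-7-hydroxy-6-methylocta-2,4-dienoyloxy]-4a,5-dimethyl-4,4a,5,6-tetrahydronaphthalen-2(3H)-one
Product: 19 (3R,4aR,5R,6S)-3-hydroxy-6-[(2E,4E,6S,7S)-7-hydroxy-6-methylocta-2,4-dienoyloxy]-4a,5-dimethyl-4,4a,5,6-tetrahydronaphthalen-2(3H)-one, via dipotassium dienolate 18 (not isolated)
Conditions: KHMDS (2.2 equiv), THF, −78 °C; trans-2-(phenylsulfonyl)-3-phenyloxaziridine (1.3 equiv), −78 °C; AcOH
Reagents that add atoms: trans-2-(phenylsulfonyl)-3-phenyloxaziridine, O=S(=O)(N1OC1c1ccccc1)c1ccccc1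
Why: Kinetic deprotonation (side-chain OH, then the α′-CH2 at C3) gives the cross-conjugated dienolate, and Davis oxaziridine enolate hydroxylation delivers oxygen to C3 anti to the axial C4a methyl, giving the equatorial, thermodynamically preferred 3R alcohol; the dienoate has no α-hydrogen and the C6 ester cannot be expelled from this enolate.

**Compound list**
1 | 2-methylcyclohex-2-en-1-one | CC1=CCCCC1=O | starting material
2 | dimethylaluminium (S)-2,3-dimethylcyclohex-1-en-1-olate | C[Al](C)OC1=C(C)[C@@H](C)CCC1 | intermediate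
3 | (3S)-2,3-dimethylcyclohexan-1-one (C2 epimer mixture) | O=C1CCC[C@H](C)C1C | intermediate
4 | methyl vinyl ketone | CC(=O)C=C | starting material
5 | (2R,3S)-2,3-dimethyl-2-(3-oxobutyl)cyclohexan-1-one | CC(=O)CC[C@@]1(C)C(=O)CCC[C@@H]1C | intermediate
6 | (4aR,5S)-4a,5-dimethyl-4,4a,5,6,7,8-hexahydronaphthalen-2(3H)-one | C1CCC2=CC(=O)CC[C@]2(C)[C@H]1C | intermediate
7 | (4aR,5S)-4a,5-dimethyl-4,4a,5,6-tetrahydronaphthalen-2(3H)-one | C1C=CC2=CC(=O)CC[C@]2(C)[C@H]1C | intermediate
8 | (4aR,5S)-4a,5-dimethyl-3,4,4a,5-tetrahydronaphthalen-2-yl acetate | C1=CC=C2C=C(OC(C)=O)CC[C@]2(C)[C@H]1C | intermediate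
9 | acetaldehyde | CC=O | starting material
10 | cis-but-2-ene | C/C=C\C | starting material
11 | B-[(Z)-but-2-enyl]diisopinocampheylborane, from (+)-Ipc2BOMe | C/C=C\CB([C@H]1C[C@H]2C[C@@H]([C@@H]1C)C2(C)C)[C@H]1C[C@H]2C[C@@H]([C@@H]1C)C2(C)C | intermediate
12 | (2S,3S)-3-methylpent-4-en-2-yl diisopinocampheylborinate | C[C@H](OB([C@H]1C[C@H]2C[C@@H]([C@@H]1C)C2(C)C)[C@H]1C[C@H]2C[C@@H]([C@@H]1C)C2(C)C)[C@@H](C)C=C | intermediate
13 | (2S,3S)-3-methylpent-4-en-2-ol | C[C@H](O)[C@@H](C)C=C | intermediate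
14 | sorbic acid, (2E,4E)-hexa-2,4-dienoic acid | C/C=C/C=C/C(=O)O | starting material
15 | (2E,4E,6S,7S)-7-hydroxy-6-methylocta-2,4-dienoic acid | C[C@H](O)[C@@H](C)/C=C/C=C/C(=O)O | intermediate
16 | (4aR,5R,6R)-4a,5-dimethyl-6-(4-nitrophenylsulfonyloxy)-4,4a,5,6-tetrahydronaphthalen-2(3H)-one | O=[N+]([O-])c1ccc(cc1)S(=O)(=O)O[C@@H]1C=CC2=CC(=O)CC[C@]2(C)[C@H]1C | intermediate
17 | (4aR,5R,6S)-6-[(2E,4E,6S,7S)-7-hydroxy-6-methylocta-2,4-dienoyloxy]-4a,5-dimethyl-4,4a,5,6-tetrahydronaphthalen-2(3H)-one | C[C@H](O)[C@@H](C)/C=C/C=C/C(=O)O[C@H]1C=CC2=CC(=O)CC[C@]2(C)[C@H]1C | intermediate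
18 | dipotassium salt of 17 (side-chain alkoxide and C2=C3 dienolate) | [K+].[K+].C[C@H]([O-])[C@@H](C)/C=C/C=C/C(=O)O[C@H]1C=CC2=CC([O-])=CC[C@]2(C)[C@H]1C | intermediate
19 | (3R,4aR,5R,6S)-3-hydroxy-6-[(2E,4E,6S,7S)-7-hydroxy-6-methylocta-2,4-dienoyloxy]-4a,5-dimethyl-4,4a,5,6-tetrahydronaphthalen-2(3H)-one | C[C@H](O)[C@@H](C)/C=C/C=C/C(=O)O[C@H]1C=CC2=CC(=O)[C@H](O)C[C@]2(C)[C@H]1C | target

**Step count**
Total steps: 8. Longest linear sequence: 6 (steps 1, 2, 3, 4, 7, 8).

**Three steps most likely to fail**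

Step 7 (the new method). The risks are attack of the peroxide at C1 instead of C6, the wrong face at C6, and epimerisation of 16 before displacement. The fallback uses known chemistry, sets out from 8 and 15 and comes back at 17. Peracid oxidation of 8 (mCPBA, NaHCO3, CH2Cl2–H2O, 0 °C, the vinylogous enol-ester oxidation used for 6-hydroxylation of steroidal dienol acetates) gives (4aR,5R,6R)-6-hydroxy-4a,5-dimethyl-4,4a,5,6-tetrahydronaphthalen-2(3H)-one F1 and its epimer (4aR,5R,6S)-6-hydroxy-4a,5-dimethyl-4,4a,5,6-tetrahydronaphthalen-2(3H)-one F2, which are separated. Acid 15 is silylated (TESCl, imidazole; then K2CO3, MeOH–H2O to free the acid) to (2E,4E,6S,7S)-6-methyl-7-(triethylsilyloxy)octa-2,4-dienoic acid F3. F1 is esterified with F3 under Mitsunobu conditions (PPh3, DIAD, toluene, inversion) and F2 under Yamaguchi conditions (retention), so both epimers give (4aR,5R,6S)-4a,5-dimethyl-6-[(2E,4E,6S,7S)-6-methyl-7-(triethylsilyloxy)octa-2,4-dienoyloxy]-4,4a,5,6-tetrahydronaphthalen-2(3H)-one F4. AcOH–THF–H2O removes the silyl ether and gives 17.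

Step 8. The strong base may epimerise C6 through the extended enolate or attack the ester. The fallback sets out from 17 and comes back at 19 by a neutral Rubottom sequence. TESOTf and Et3N (CH2Cl2, −78 to 0 °C) silylate the side-chain hydroxyl and give the kinetic silyl dienol ether (4aR,5R,6S)-4a,5-dimethyl-2-(triethylsilyloxy)-6-[(2E,4E,6S,7S)-6-methyl-7-(triethylsilyloxy)octa-2,4-dienoyloxy]-4,4a,5,6-tetrahydronaphthalene F5. Oxidation with mCPBA (NaHCO3, −20 °C) gives (3R,4aR,5R,6S)-4a,5-dimethyl-3-(triethylsilyloxy)-6-[(2E,4E,6S,7S)-6-methyl-7-(triethylsilyloxy)octa-2,4-dienoyloxy]-4,4a,5,6-tetrahydronaphthalen-2(3H)-one F6. 1 M HCl–THF removes both silyl groups and gives 19.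

Step 6. The risks are metathesis at the C2=C3 bond of sorbic acid and slow reaction of the allylically branched alkene. The fallback sets out from 13 and comes back at 15 by olefination instead of metathesis. TBSCl and imidazole give tert-butyldimethyl{[(2S,3S)-3-methylpent-4-en-2-yl]oxy}silane F7. Ozonolysis (O3, CH2Cl2, −78 °C; Me2S) gives (2R,3S)-3-(tert-butyldimethylsilyloxy)-2-methylbutanal F8. Vinylogous Horner–Wadsworth–Emmons reaction with triethyl 4-phosphonocrotonate (LiHMDS, THF, −78 to 0 °C) gives ethyl (2E,4E,6S,7S)-7-(tert-butyldimethylsilyloxy)-6-methylocta-2,4-dienoate F9. LiOH (THF–H2O) gives (2E,4E,6S,7S)-7-(tert-butyldimethylsilyloxy)-6-methylocta-2,4-dienoic acid F10. HF·pyridine then gives 15.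

**Further compounds**
F1 | step 7 | (4aR,5R,6R)-6-hydroxy-4a,5-dimethyl-4,4a,5,6-tetrahydronaphthalen-2(3H)-one | O[C@@H]1C=CC2=CC(=O)CC[C@]2(C)[C@H]1C
F2 | step 7 | (4aR,5R,6S)-6-hydroxy-4a,5-dimethyl-4,4a,5,6-tetrahydronaphthalen-2(3H)-one | O[C@H]1C=CC2=CC(=O)CC[C@]2(C)[C@H]1C
F3 | step 7 | (2E,4E,6S,7S)-6-methyl-7-(triethylsilyloxy)octa-2,4-dienoic acid | C[C@H](O[Si](CC)(CC)CC)[C@@H](C)/C=C/C=C/C(=O)O
F4 | step 7 | (4aR,5R,6S)-4a,5-dimethyl-6-[(2E,4E,6S,7S)-6-methyl-7-(triethylsilyloxy)octa-2,4-dienoyloxy]-4,4a,5,6-tetrahydronaphthalen-2(3H)-one | C[C@H](O[Si](CC)(CC)CC)[C@@H](C)/C=C/C=C/C(=O)O[C@H]1C=CC2=CC(=O)CC[C@]2(C)[C@H]1C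
F5 | step 8 | (4aR,5R,6S)-4a,5-dimethyl-2-(triethylsilyloxy)-6-[(2E,4E,6S,7S)-6-methyl-7-(triethylsilyloxy)octa-2,4-dienoyloxy]-4,4a,5,6-tetrahydronaphthalene | C[C@H](O[Si](CC)(CC)CC)[C@@H](C)/C=C/C=C/C(=O)O[C@H]1C=CC2=CC(O[Si](CC)(CC)CC)=CC[C@]2(C)[C@H]1C
F6 | step 8 | (3R,4aR,5R,6S)-4a,5-dimethyl-3-(triethylsilyloxy)-6-[(2E,4E,6S,7S)-6-methyl-7-(triethylsilyloxy)octa-2,4-dienoyloxy]-4,4a,5,6-tetrahydronaphthalen-2(3H)-one | C[C@H](O[Si](CC)(CC)CC)[C@@H](C)/C=C/C=C/C(=O)O[C@H]1C=CC2=CC(=O)[C@H](O[Si](CC)(CC)CC)C[C@]2(C)[C@H]1C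
F7 | step 6 | tert-butyldimethyl{[(2S,3S)-3-methylpent-4-en-2-yl]oxy}silane | C[C@H](O[Si](C)(C)C(C)(C)C)[C@@H](C)C=C
F8 | step 6 | (2R,3S)-3-(tert-butyldimethylsilyloxy)-2-methylbutanal | C[C@H](O[Si](C)(C)C(C)(C)C)[C@@H](C)C=O
F9 | step 6 | ethyl (2E,4E,6S,7S)-7-(tert-butyldimethylsilyloxy)-6-methylocta-2,4-dienoate | C[C@H](O[Si](C)(C)C(C)(C)C)[C@@H](C)/C=C/C=C/C(=O)OCC
F10 | step 6 | (2E,4E,6S,7S)-7-(tert-butyldimethylsilyloxy)-6-methylocta-2,4-dienoic acid | C[C@H](O[Si](C)(C)C(C)(C)C)[C@@H](C)/C=C/C=C/C(=O)O
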